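The ratio we count is picks per flip, a pick being a substrate turned into product and a flip a substrate turned into its mirror image (racemisation): a working catalyst seems to pick left-handed substrate faster than right-handed substrate, which in the oak run had lost 1.00 part to the left-handed substrate's 3.40 at the first reading. We therefore take the excess E of right-handed over left-handed among what is left to follow pick rate over flip rate.

in all of them: left-handed substrate 0.10 M; right-handed substrate 0.10 M
- larch: partner 0.22 M; catalyst 11 mM; added ligand 8 mM; run made earlier
- alder: partner 0.22 M; catalyst 22 mM; added ligand 8 mM; run made earlier
- oak: partner 0.22 M; catalyst 31 mM; added ligand 8 mM; run made earlier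
- midnight: partner 0.220 M; catalyst 13 mM; added ligand 8.0 mM; time 15 min
- winter: partner 0.220 M; catalyst 40 mM; added ligand 8.0 mM; time 15 min

| run | time / min | right-handed substrate / % | left-handed substrate / % | left-handed product / % |
|---|---|---|---|---|
| larch | 1.33 | 47 | 51 | 4 |
| larch | 3.00 | 47 | 41 | 11 |
| larch | 6.00 | 45 | 39 | 19 |
| larch | 15.0 | 35 | 30 | 26 |
| alder | 4.00 | 40 | 24 | 25 |
| alder | 8.00 | 31 | 22 | 32 |
| alder | 12.0 | 23 | 16 | 33 |
| alder | 15.0 | 24 | 18 | 37 |
| oak | 1.33 | 45 | 33 | 18 |
| oak | 3.00 | 39 | 23 | 30 |
| oak | 6.00 | 28 | 20 | 39 |
| oak | 15.0 | 17 | 12 | 39 |

(scatter of a reading: 2 percentage points)

- catalyst is single-handed; left-handed substrate and right-handed substrate are mirror images of each other, charged as a racemate, each of them at the stated concentration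
- the numbers in the tables scatter with a standard deviation of 2 percentage points
- what may be going on: catalyst + added ligand <-> idle complex; left-handed product <-> right-handed product; catalyst <-> dormant form; left-handed substrate <-> right-handed substrate; partner + catalyst + right-handed substrate -> catalyst + right-handed product; partner + catalyst + left-handed substrate -> catalyst + left-handed product
- an excess is below zero if the other one leads

- the flask that ends with the higher excess of right-handed substrate over left-handed substrate among what is left of the two, or "neither" when 2 percentage points or less lies between them (midnight / winter / neither)
- excess of right-handed substrate over left-handed substrate among what is left of the two at the end, midnight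
- excess of right-handed substrate over left-handed substrate among what is left of the two at the end, winter

Each pick takes one partner, so we write E = g·b, with b the share of partner left, taken from the substrate gone, and g the grip, the excess per unit of b. The last readings give:

larch: E = 7.69%, b = 0.682, g = 0.113

oak: E = 17.2%, b = 0.355, g = 0.486

Our first link, that the added ligand holds its whole charge of catalyst, makes oak's grip 7.67 times larch's, but the readings give less than that, 4.31 times. So we reforge it: a straight line through both runs reaches zero grip at h = 4.96 mM of catalyst, less than the ligand charged. The alder run, not used for the line, tests it:

alder: g·b = 15.0%, read 14.3%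

We let b fall as a power of the neighbouring run's b, the power being the ratio of catalyst minus h. Winter holds more catalyst than the oak run, so its figure is an extrapolation.

midnight: g = 0.150, b = 0.601, E = 9.02%

winter: g = 0.654, b = 0.248, E = 16.2%

The forecast named winter, with 9% and 15%, the second below our figure, on the ground that the difference in rate constants “falls as partner is consumed”.

The flasks give winter as the higher, with midnight at 7.64% and winter at 17.8%.

    catalyst + added ligand ⇌ idle complex, settled at all times (K = 550 L mol⁻¹)
    left-handed product ⇌ right-handed product (k = 0.00105 s⁻¹)
    catalyst ⇌ dormant form (K = 0.520, k = 0.00196 s⁻¹)
    left-handed substrate ⇌ right-handed substrate (k = 0.00260 s⁻¹)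
    partner + catalyst + right-handed substrate → catalyst + right-handed product (k = 0.173 L² mol⁻² s⁻¹)
    partner + catalyst + left-handed substrate → catalyst + left-handed product (k = 1.31 L² mol⁻² s⁻¹)

At 4.96 min midnight uses left-handed substrate by its pick at 0.46 of the forward rate of its flip alone, so at that moment this pick runs slower than that forward flip. The grip times midnight's partner left at the end, 62%, gives 9.24% against the 7.64% it holds, and the same midnight flask left until 1.0 h, with 31.3% of its partner left, gives 4.71% by the grip and holds 3.70%.

The numbers in the tables were generated by integration for substances that don't exist; noise was put on by code.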